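**Plan**
1. Retrosynthesis: the benzyl-type ethers and the stilbene C–C bond (Heck) are cut first. The benzene ring of the catechol-bearing benzofuran (ring C) is then taken back to a cyclohexenone, and the furan bond O1–C2 of that benzofuran is exchanged for a C3a–C2 bond, giving a spiro-cyclopropane on a cyclohexane-1,3-dione.
2. Enabling feature: in that benzofuran C-3a lies between two oxygen-bearing ring carbons (C-4 and C-7a), so ring C is a masked 1,3-dione whose C-2 can carry the cyclopropane. O1–C2 is benzylic to the para-oxygenated catechol ring, so only that cyclopropane bond ionises.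
3. The cyclopropane is cut into three parts: the dione, 3,4-bis(benzyloxy)benzaldehyde and a chiral 3,5-bis(benzyloxy)benzyl sulfonium ylide. The dione ring is cut to an enone plus malonate, and the styryl-bearing dihydrobenzofuran is cut at C2–C3 to an aryldiazoacetate.
4. Forward order: styryl-side dihydrofuran (C–H insertion) → ring C as saturated dione → cyclopropane → catechol-side dihydrofuran by three-to-five ring expansion → ring C aromatised → stilbene → deprotection.
5. Stereochemistry: a chiral rhodium carboxylate sets C-2 of the first dihydrofuran and base epimerisation sets its trans C-3. The chiral sulfonium ylide sets C-3 of the second dihydrofuran and the ring expansion sets its C-2 trans.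

Key step: step 11

Assumption: Rh2(S-PTTL)4 is taken to insert with the (2R) sense and the ylide of (1R,4R,5R)-isothiocineole to deliver the (2S) cyclopropane carbon; if either sense proves opposite, the mirror-image catalyst or sulfide is used.

Shorthand: LU = (2R,3R)-6-bromo-4-{[4-(benzyloxy)benzyl]oxy}-2-[4-(benzyloxy)phenyl]-2,3-dihydro-1-benzofuran-3-yl. Ring B is the benzene ring of this unit; ring C is the benzene ring of the catechol-bearing benzofuran.

**Route**

Step 1
Reactants: 1 5-bromobenzene-1,3-diol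
Product: 2 5-bromo-2-iodobenzene-1,3-diol
Conditions: I2, NaHCO3, H2O–THF, 0 °C → rt
Reagents that add atoms: iodine, II
Why: Electrophilic aromatic iodination should go to the carbon between the two hydroxyl groups, the most activated ring position and the only one not flanked by bromine, as in the iodination of resorcinol to 2-iodoresorcinol.

Step 2
Reactants: 2 5-bromo-2-iodobenzene-1,3-diol; 3 4-(benzyloxy)benzyl chloride
Product: 4 5-bromo-2-iodo-1,3-bis{[4-(benzyloxy)benzyl]oxy}benzene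
Conditions: K2CO3, Bu4NI (cat.), DMF, 60 °C
Reagents that add atoms: 4-(benzyloxy)benzyl chloride 3, ClCc1ccc(OCc2ccccc2)cc1
Why: Williamson ether synthesis on both phenols installs two identical groups, one of which later becomes the C–H insertion site while the other protects the ring B phenol.

Step 3
Reactants: 4 5-bromo-2-iodo-1,3-bis{[4-(benzyloxy)benzyl]oxy}benzene; 5 (2-ethoxy-2-oxoethyl)zinc bromide
Product: 6 ethyl 2-(4-bromo-2,6-bis{[4-(benzyloxy)benzyl]oxy}phenyl)acetate
Conditions: Pd2(dba)3 (2 mol %), XPhos (8 mol %), THF, rt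
Reagents that add atoms: (2-ethoxy-2-oxoethyl)zinc bromide 5, CCOC(=O)C[Zn]Br
Why: Negishi-type α-arylation with a Reformatsky reagent should be selective because zerovalent palladium inserts into the C–I bond much faster than into the C–Br bond at room temperature, which keeps the bromide for the late Heck reaction.

Step 4
Reactants: 6 ethyl 2-(4-bromo-2,6-bis{[4-(benzyloxy)benzyl]oxy}phenyl)acetate
Product: 7 ethyl 2-(4-bromo-2,6-bis{[4-(benzyloxy)benzyl]oxy}phenyl)-2-diazoacetate
Conditions: 4-acetamidobenzenesulfonyl azide, DBU, MeCN, 0 °C → rt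
Reagents that add atoms: 4-acetamidobenzenesulfonyl azide, CC(=O)Nc1ccc(cc1)S(=O)(=O)N=[N+]=[N-]
Why: Regitz diazo transfer to the aryl-activated ester methylene gives the donor/acceptor diazo compound.

Step 5
Reactants: 7 ethyl 2-(4-bromo-2,6-bis{[4-(benzyloxy)benzyl]oxy}phenyl)-2-diazoacetate
Product: 8 ethyl (2R,3S)-6-bromo-4-{[4-(benzyloxy)benzyl]oxy}-2-[4-(benzyloxy)phenyl]-2,3-dihydro-1-benzofuran-3-carboxylate (cis)
Conditions: Rh2(S-PTTL)4 [dirhodium tetrakis(N-phthaloyl-(S)-tert-leucinate)] (1 mol %), toluene, −60 → −20 °C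
Reagents that add atoms: none
Why: Intramolecular 1,5 C–H insertion of the divalent-rhodium donor/acceptor carbenoid into an ether benzylic C–H bond (the two ortho ether groups are equivalent) closes the dihydrofuran, and the chiral carboxylate ligands set C-2 as (R) in the cis ester, the usual outcome for 2-(benzyloxy)aryl diazoacetates.

Step 6
Reactants: 8 ethyl (2R,3S)-6-bromo-4-{[4-(benzyloxy)benzyl]oxy}-2-[4-(benzyloxy)phenyl]-2,3-dihydro-1-benzofuran-3-carboxylate (cis)
Product: 9 ethyl (2R,3R)-6-bromo-4-{[4-(benzyloxy)benzyl]oxy}-2-[4-(benzyloxy)phenyl]-2,3-dihydro-1-benzofuran-3-carboxylate (trans)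
Conditions: NaOEt (0.2 equiv), EtOH–THF, 0 °C → rt
Reagents that add atoms: none
Why: Base-mediated epimerisation of the ester α-carbon moves C-3 to the thermodynamically preferred trans arrangement while C-2 is untouched.

Step 7
Reactants: 9 ethyl (2R,3R)-6-bromo-4-{[4-(benzyloxy)benzyl]oxy}-2-[4-(benzyloxy)phenyl]-2,3-dihydro-1-benzofuran-3-carboxylate (trans); 11 1-(triphenylphosphoranylidene)propan-2-one
Product: 12 (E)-4-(LU)but-3-en-2-one, via aldehyde 10 (not isolated)
Conditions: i-Bu2AlH, CH2Cl2, −78 °C; aq. potassium sodium tartrate; then 11, toluene, 60 °C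
Reagents that add atoms: 1-(triphenylphosphoranylidene)propan-2-one 11, CC(=O)C=P(c1ccccc1)(c1ccccc1)c1ccccc1
Why: Partial ester reduction through the stable aluminium hemiacetal and Wittig olefination with a stabilised ylide under neutral conditions should give the (E)-enone without loss of the trans C-3 centre, which is the thermodynamic one.

Step 8
Reactants: 12 (E)-4-(LU)but-3-en-2-one; 13 dimethyl malonate
Product: 16 5-(LU)cyclohexane-1,3-dione, via keto ester 14 (not isolated), via keto acid 15 (not isolated)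
Conditions: NaOMe, MeOH, rt then 65 °C; 2 M NaOH, 50 °C; AcOH to pH 4, 60 °C
Reagents that add atoms: dimethyl malonate 13, COC(=O)CC(=O)OC
Why: Michael addition of sodium malonate, Claisen (Dieckmann-type) closure, saponification and decarboxylation build ring C as a saturated dione; using pre-formed sodium malonate without free methoxide limits γ-deprotonation of the enone, and C-5 of the dione is not a stereocentre.

Step 9
Reactants: 17 3,5-bis(benzyloxy)benzyl bromide; 18 (1R,4R,5R)-4,7,7-trimethyl-6-thiabicyclo[3.2.1]octane (isothiocineole)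
Product: 19 S-[3,5-bis(benzyloxy)benzyl]isothiocineolium trifluoromethanesulfonate
Conditions: LiOTf, CH2Cl2–H2O, rt
Reagents that add atoms: isothiocineole 18, C[C@@H]1CC[C@@H]2C[C@H]1SC2(C)C; lithium trifluoromethanesulfonate, [Li+].[O-]S(=O)(=O)C(F)(F)F
Why: S-Alkylation of the sulfide by the benzylic bromide with triflate metathesis should give a bench-stable sulfonium salt, alkylated on the less hindered lone pair of sulfur.

Step 10
Reactants: 16 5-(LU)cyclohexane-1,3-dione; 20 3,4-bis(benzyloxy)benzaldehyde; 19 S-[3,5-bis(benzyloxy)benzyl]isothiocineolium trifluoromethanesulfonate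
Product: 23 (1S,2S)-1-[3,4-bis(benzyloxy)phenyl]-2-[3,5-bis(benzyloxy)phenyl]-6-(LU)spiro[2.5]octane-4,8-dione, via alkylidene dione 21 (not isolated), via sulfonium ylide 22 (not isolated)
Conditions: 16 added slowly to 20, piperidinium acetate (10 mol %), 4 Å MS, CH2Cl2, rt; solvent exchange to THF; added to ylide 22 [from 19, LiN(SiMe3)2, THF, −78 °C]; −78 → 0 °C; Et3N-deactivated silica
Reagents that add atoms: 3,4-bis(benzyloxy)benzaldehyde 20, O=Cc1ccc(OCc2ccccc2)c(OCc2ccccc2)c1; sulfonium salt 19, C[C@@H]1CC[C@@H]2C[C@H]1[S@@+](Cc1cc(OCc3ccccc3)cc(OCc3ccccc3)c1)C2(C)C.[O-]S(=O)(=O)C(F)(F)F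
Why: Proposed new method: Knoevenagel condensation gives the alkylidene dione, the chiral benzylic ylide adds to its β-carbon, and the lithium-chelated diketonate of the betaine then displaces the sulfide through carbon (3-exo-tet, inversion), as 1,3-dione enolates do with γ-sulfonium leaving groups, so that three components are joined at the future C-3a; the ylide carbon, the only cyclopropane centre that survives step 11, is fixed by the face selectivity of the isothiocineole ylide and the invertive closure; the closest known reactions are chiral-sulfide-mediated benzylidene transfer to enones (Corey–Chaykovsky cyclopropanation) and sulfonium-ylide cyclopropanation of 2-arylidene-1,3-diones.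

Step 11
Reactants: 23 (1S,2S)-1-[3,4-bis(benzyloxy)phenyl]-2-[3,5-bis(benzyloxy)phenyl]-6-(LU)spiro[2.5]octane-4,8-dione
Product: 24 (2S,3S)-2-[3,4-bis(benzyloxy)phenyl]-3-[3,5-bis(benzyloxy)phenyl]-6-(LU)-3,5,6,7-tetrahydro-1-benzofuran-4(2H)-one
Conditions: Sc(OTf)3 (5 mol %), 4 Å MS, CH2Cl2, −20 °C → rt
Reagents that add atoms: none
Why: Sc(OTf)3 binds the 1,3-dione of the donor–acceptor cyclopropane, and the bond from the spiro carbon to the carbon bearing the 3,4-bis(benzyloxy)phenyl ring heterolyses to a scandium diketonate/para-benzyloxybenzylic cation zwitterion that recombines at oxygen, a three-to-five ring expansion of the Cloke–Wilson type. The closest known reaction is the acid-catalysed ring-opening cyclisation of 1-aryl cyclohexane-1,3-dione-2-spirocyclopropanes to 2-aryl tetrahydrobenzofuran-4-ones. The dihydrofuran closes by O-alkylation of the enolate onto the benzylic cation in a 5-(enolendo)-exo-trig mode. C-3 keeps its cyclopropane configuration because none of its bonds is broken, and C-2 is set in the closure anti to the C-3 aryl group, with reversible ionisation of the new C2–O bond draining any cis isomer to trans. The step needs cleavage of only one of the two cyclopropane bonds at the spiro carbon, secured by the para-oxygen of the catechol ring against the two meta-oxygens of the resorcinol ring, and O- over C-closure, secured by the stability of the vinylogous ester; the catalytic aprotic Lewis acid should leave the first dihydrofuran and its 4-(benzyloxy)benzyl ether intact.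

Step 12
Reactants: 24 (2S,3S)-2-[3,4-bis(benzyloxy)phenyl]-3-[3,5-bis(benzyloxy)phenyl]-6-(LU)-3,5,6,7-tetrahydro-1-benzofuran-4(2H)-one
Product: 26 (2S,3S)-2-[3,4-bis(benzyloxy)phenyl]-3-[3,5-bis(benzyloxy)phenyl]-6-(LU)-2,3-dihydro-1-benzofuran-4-ol, via selenide 25 (not isolated)
Conditions: LiN(SiMe3)2, THF, −78 °C; PhSeBr; then H2O2 (30 %), pyridine, CH2Cl2, 0 °C → rt
Reagents that add atoms: none
Why: Kinetic α′-deprotonation of the vinylogous ester at C-5, selenenylation and selenoxide syn-elimination give a cross-conjugated dienone that tautomerises to the phenol (aromatisation of ring C), while the dihydrofuran is not dehydrogenated and the C-6 epimers converge.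

Step 13
Reactants: 26 (2S,3S)-2-[3,4-bis(benzyloxy)phenyl]-3-[3,5-bis(benzyloxy)phenyl]-6-(LU)-2,3-dihydro-1-benzofuran-4-ol; 27 4-(benzyloxy)styrene
Product: 28 heptabenzyl-type protected target [bromine of 26 replaced by (E)-2-[4-(benzyloxy)phenyl]ethenyl]
Conditions: Pd(OAc)2 (5 mol %), P(o-tol)3 (10 mol %), Et3N, DMF, 100 °C
Reagents that add atoms: 4-(benzyloxy)styrene 27, C=Cc1ccc(OCc2ccccc2)cc1
Why: Mizoroki–Heck reaction of the aryl bromide gives the (E)-stilbene by syn-insertion and syn-β-hydride elimination, and the stilbene is introduced only after the Lewis-acid and selenium steps that it would not survive.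

Step 14
Reactants: 28 heptabenzyl-type protected target
Product: 29 CNP0107857.3 (target)
Conditions: BCl3, C6HMe5, CH2Cl2, −78 °C; MeOH quench
Reagents that add atoms: none
Why: Lewis-acid debenzylation with pentamethylbenzene as a non-basic cation scavenger should cleave the six benzyl ethers and the 4-(benzyloxy)benzyl ether at low temperature without hydrogenating the stilbene and without the protic acid that would cyclise it.

**Compound list**
1 | 5-bromobenzene-1,3-diol | Oc1cc(Br)cc(O)c1 | starting material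
2 | 5-bromo-2-iodobenzene-1,3-diol | Oc1cc(Br)cc(O)c1I | intermediate
3 | 4-(benzyloxy)benzyl chloride | ClCc1ccc(OCc2ccccc2)cc1 | starting material
4 | 5-bromo-2-iodo-1,3-bis{[4-(benzyloxy)benzyl]oxy}benzene | Brc1cc(OCc2ccc(OCc3ccccc3)cc2)c(I)c(OCc2ccc(OCc3ccccc3)cc2)c1 | intermediate
5 | (2-ethoxy-2-oxoethyl)zinc bromide (THF solution) | CCOC(=O)C[Zn]Br | starting material
6 | ethyl 2-(4-bromo-2,6-bis{[4-(benzyloxy)benzyl]oxy}phenyl)acetate | CCOC(=O)Cc1c(OCc2ccc(OCc3ccccc3)cc2)cc(Br)cc1OCc1ccc(OCc2ccccc2)cc1 | intermediate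
7 | ethyl 2-(4-bromo-2,6-bis{[4-(benzyloxy)benzyl]oxy}phenyl)-2-diazoacetate | CCOC(=O)C(=[N+]=[N-])c1c(OCc2ccc(OCc3ccccc3)cc2)cc(Br)cc1OCc1ccc(OCc2ccccc2)cc1 | intermediate
8 | ethyl (2R,3S)-6-bromo-4-{[4-(benzyloxy)benzyl]oxy}-2-[4-(benzyloxy)phenyl]-2,3-dihydro-1-benzofuran-3-carboxylate (cis) | Brc1cc(OCc2ccc(OCc3ccccc3)cc2)c2c(c1)O[C@@H](c1ccc(OCc3ccccc3)cc1)[C@H]2C(=O)OCC | intermediate
9 | ethyl (2R,3R)-6-bromo-4-{[4-(benzyloxy)benzyl]oxy}-2-[4-(benzyloxy)phenyl]-2,3-dihydro-1-benzofuran-3-carboxylate (trans) | Brc1cc(OCc2ccc(OCc3ccccc3)cc2)c2c(c1)O[C@@H](c1ccc(OCc3ccccc3)cc1)[C@@H]2C(=O)OCC | intermediate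
10 | (2R,3R)-6-bromo-4-{[4-(benzyloxy)benzyl]oxy}-2-[4-(benzyloxy)phenyl]-2,3-dihydro-1-benzofuran-3-carbaldehyde (LU–CHO) | Brc1cc(OCc2ccc(OCc3ccccc3)cc2)c2c(c1)O[C@@H](c1ccc(OCc3ccccc3)cc1)[C@@H]2C=O | intermediate (not isolated)
11 | 1-(triphenylphosphoranylidene)propan-2-one | CC(=O)C=P(c1ccccc1)(c1ccccc1)c1ccccc1 | starting material
12 | (E)-4-(LU)but-3-en-2-one | Brc1cc(OCc2ccc(OCc3ccccc3)cc2)c2c(c1)O[C@@H](c1ccc(OCc3ccccc3)cc1)[C@@H]2/C=C/C(C)=O | intermediate
13 | dimethyl malonate | COC(=O)CC(=O)OC | starting material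
14 | methyl 6-(LU)-2,4-dioxocyclohexane-1-carboxylate (sodium enolate in the flask; mixture of diastereomers at the two new ring carbons) | Brc1cc(OCc2ccc(OCc3ccccc3)cc2)c2c(c1)O[C@@H](c1ccc(OCc3ccccc3)cc1)[C@@H]2C1CC(=O)CC(=O)C1C(=O)OC | intermediate (not isolated)
15 | 6-(LU)-2,4-dioxocyclohexane-1-carboxylic acid (mixture of diastereomers at the two new ring carbons) | Brc1cc(OCc2ccc(OCc3ccccc3)cc2)c2c(c1)O[C@@H](c1ccc(OCc3ccccc3)cc1)[C@@H]2C1CC(=O)CC(=O)C1C(O)=O | intermediate (not isolated)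
16 | 5-(LU)cyclohexane-1,3-dione | Brc1cc(OCc2ccc(OCc3ccccc3)cc2)c2c(c1)O[C@@H](c1ccc(OCc3ccccc3)cc1)[C@@H]2C1CC(=O)CC(=O)C1 | intermediate
17 | 3,5-bis(benzyloxy)benzyl bromide | BrCc1cc(OCc2ccccc2)cc(OCc2ccccc2)c1 | starting material
18 | (1R,4R,5R)-4,7,7-trimethyl-6-thiabicyclo[3.2.1]octane (isothiocineole) | C[C@@H]1CC[C@@H]2C[C@H]1SC2(C)C | starting material
19 | S-[3,5-bis(benzyloxy)benzyl]isothiocineolium trifluoromethanesulfonate (benzyl on the sulfur lone pair anti to the three-carbon bridge) | C[C@@H]1CC[C@@H]2C[C@H]1[S@@+](Cc1cc(OCc3ccccc3)cc(OCc3ccccc3)c1)C2(C)C.[O-]S(=O)(=O)C(F)(F)F | intermediate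
20 | 3,4-bis(benzyloxy)benzaldehyde | O=Cc1ccc(OCc2ccccc2)c(OCc2ccccc2)c1 | starting material
21 | 2-[3,4-bis(benzyloxy)benzylidene]-5-(LU)cyclohexane-1,3-dione (either orientation of the exocyclic bond relative to C-5) | Brc1cc(OCc2ccc(OCc3ccccc3)cc2)c2c(c1)O[C@@H](c1ccc(OCc3ccccc3)cc1)[C@@H]2C1CC(=O)C(=Cc3ccc(OCc4ccccc4)c(OCc4ccccc4)c3)C(=O)C1 | intermediate (not isolated)
22 | sulfonium ylide of 19 | C[C@@H]1CC[C@@H]2C[C@H]1[S@@+]([CH-]c1cc(OCc3ccccc3)cc(OCc3ccccc3)c1)C2(C)C | intermediate (not isolated)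
23 | (1S,2S)-1-[3,4-bis(benzyloxy)phenyl]-2-[3,5-bis(benzyloxy)phenyl]-6-(LU)spiro[2.5]octane-4,8-dione (trans cyclopropane; both orientations of C-6 relative to the cyclopropane) | Brc1cc(OCc2ccc(OCc3ccccc3)cc2)c2c(c1)O[C@@H](c1ccc(OCc3ccccc3)cc1)[C@@H]2C1CC(=O)C3(C(=O)C1)[C@H](c1ccc(OCc4ccccc4)c(OCc4ccccc4)c1)[C@H]3c1cc(OCc4ccccc4)cc(OCc4ccccc4)c1 | intermediate
24 | (2S,3S)-2-[3,4-bis(benzyloxy)phenyl]-3-[3,5-bis(benzyloxy)phenyl]-6-(LU)-3,5,6,7-tetrahydro-1-benzofuran-4(2H)-one (C-6 epimers) | Brc1cc(OCc2ccc(OCc3ccccc3)cc2)c2c(c1)O[C@@H](c1ccc(OCc3ccccc3)cc1)[C@@H]2C1CC(=O)C3=C(C1)O[C@H](c1ccc(OCc4ccccc4)c(OCc4ccccc4)c1)[C@H]3c1cc(OCc4ccccc4)cc(OCc4ccccc4)c1 | intermediate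
25 | 5-(phenylselanyl) derivative of 24 (mixture of C-5 and C-6 epimers) | Brc1cc(OCc2ccc(OCc3ccccc3)cc2)c2c(c1)O[C@@H](c1ccc(OCc3ccccc3)cc1)[C@@H]2C1C([Se]c4ccccc4)C(=O)C3=C(C1)O[C@H](c1ccc(OCc4ccccc4)c(OCc4ccccc4)c1)[C@H]3c1cc(OCc4ccccc4)cc(OCc4ccccc4)c1 | intermediate (not isolated)
26 | (2S,3S)-2-[3,4-bis(benzyloxy)phenyl]-3-[3,5-bis(benzyloxy)phenyl]-6-(LU)-2,3-dihydro-1-benzofuran-4-ol | Brc1cc(OCc2ccc(OCc3ccccc3)cc2)c2c(c1)O[C@@H](c1ccc(OCc3ccccc3)cc1)[C@@H]2c1cc(O)c3c(c1)O[C@H](c1ccc(OCc4ccccc4)c(OCc4ccccc4)c1)[C@H]3c1cc(OCc4ccccc4)cc(OCc4ccccc4)c1 | intermediate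
27 | 4-(benzyloxy)styrene | C=Cc1ccc(OCc2ccccc2)cc1 | starting material
28 | heptabenzyl-type protected target: 26 with bromine replaced by (E)-2-[4-(benzyloxy)phenyl]ethenyl | c1ccccc1COc1ccc(/C=C/c2cc(OCc4ccc(OCc5ccccc5)cc4)c3c(c2)O[C@@H](c2ccc(OCc4ccccc4)cc2)[C@@H]3c2cc(O)c3c(c2)O[C@H](c2ccc(OCc4ccccc4)c(OCc4ccccc4)c2)[C@H]3c2cc(OCc4ccccc4)cc(OCc4ccccc4)c2)cc1 | intermediate
29 | CNP0107857.3: (2S,3S)-2-(3,4-dihydroxyphenyl)-3-(3,5-dihydroxyphenyl)-6-{(2R,3R)-4-hydroxy-2-(4-hydroxyphenyl)-6-[(E)-2-(4-hydroxyphenyl)ethenyl]-2,3-dihydro-1-benzofuran-3-yl}-2,3-dihydro-1-benzofuran-4-ol | Oc1ccc(/C=C/c2cc(O)c3c(c2)O[C@@H](c2ccc(O)cc2)[C@@H]3c2cc(O)c3c(c2)O[C@H](c2ccc(O)c(O)c2)[C@H]3c2cc(O)cc(O)c2)cc1 | target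

**Step count and risks**

Total steps: 14. Longest linear sequence: 13 (steps 1–8 and 10–14; step 9 is a one-step side branch).

Steps most likely to fail:

Step 10 (bears the label). The ylide may add with poor facial selectivity, the betaine may close through oxygen instead of carbon, or the alkylidene dione may be consumed by a second molecule of dione before the ylide arrives. The fallback uses known chemistry, sets out from 16, 17 and 20 and comes back at 23. Bromide 17 and triethyl phosphite give diethyl [3,5-bis(benzyloxy)benzyl]phosphonate F1 (Arbuzov), and Horner–Wadsworth–Emmons reaction with 20 gives (E)-3,4,3′,5′-tetrakis(benzyloxy)stilbene F2. Bromodimethylsulfonium bromide adds anti across the alkene, with sulfur at the catechol-side carbon, to give the racemic (2-bromo-1,2-diarylethyl)dimethylsulfonium bromide F3. F3 and dione 16 with K2CO3 in EtOAc react by conjugate addition to the vinylsulfonium formed in the flask and 3-exo-tet closure, the established way to cyclohexane-1,3-dione-2-spirocyclopropanes. This should give 23 together with its (1R,2R)-cyclopropane diastereomer F4; the two are separated by preparative HPLC and the route continues from 23.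

Step 5. The doubly ortho-substituted carbenoid may insert with low enantio- or cis/trans control or be lost to carbene dimerisation. The fallback sets out from 7 and comes back at 9. Achiral Rh2(OAc)4 gives the cis ester as a racemate, that is 8 with its enantiomer, the (2S,3R) cis ester F5. NaOH in EtOH–H2O epimerises and saponifies it to the racemic trans acid. Classical resolution by crystallisation of the salt with one enantiomer of 1-phenylethylamine gives the (2R,3R) acid F6 and leaves the (2S,3S) acid F7 in the mother liquor. EtI and K2CO3 in DMF convert F6 into 9.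

Step 14. Lewis-acid ionisation of the benzylic C2–O bonds, or cyclisation of the electron-rich stilbene onto ring C, may occur during debenzylation. The fallback sets out from 26 and comes back at 29; it removes the benzyl groups before the stilbene is present and finishes under basic conditions. BCl3 and C6HMe5 at −78 °C convert 26 into the heptaphenol bromide F8. Ac2O in pyridine gives the heptaacetate F9. Heck reaction of F9 with 4-acetoxystyrene (Pd(OAc)2, P(o-tol)3, Et3N, DMF) gives the octaacetate F10. K2CO3 in MeOH at 0 °C then gives 29.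

Further compounds
F1 | step 10 | diethyl [3,5-bis(benzyloxy)benzyl]phosphonate | CCOP(=O)(Cc1cc(OCc2ccccc2)cc(OCc2ccccc2)c1)OCC
F2 | step 10 | (E)-3,4,3′,5′-tetrakis(benzyloxy)stilbene | c1ccccc1COc1ccc(/C=C/c2cc(OCc3ccccc3)cc(OCc3ccccc3)c2)cc1OCc1ccccc1
F3 | step 10 | {1-[3,4-bis(benzyloxy)phenyl]-2-[3,5-bis(benzyloxy)phenyl]-2-bromoethyl}dimethylsulfonium bromide (racemic; relative configuration from anti addition shown) | C[S+](C)[C@@H](c1ccc(OCc2ccccc2)c(OCc2ccccc2)c1)[C@H](Br)c1cc(OCc2ccccc2)cc(OCc2ccccc2)c1.[Br-]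
F4 | step 10 | (1R,2R)-1-[3,4-bis(benzyloxy)phenyl]-2-[3,5-bis(benzyloxy)phenyl]-6-(LU)spiro[2.5]octane-4,8-dione | Brc1cc(OCc2ccc(OCc3ccccc3)cc2)c2c(c1)O[C@@H](c1ccc(OCc3ccccc3)cc1)[C@@H]2C1CC(=O)C3(C(=O)C1)[C@@H](c1ccc(OCc4ccccc4)c(OCc4ccccc4)c1)[C@@H]3c1cc(OCc4ccccc4)cc(OCc4ccccc4)c1
F5 | step 5 | ethyl (2S,3R)-6-bromo-4-{[4-(benzyloxy)benzyl]oxy}-2-[4-(benzyloxy)phenyl]-2,3-dihydro-1-benzofuran-3-carboxylate (enantiomer of 8) | Brc1cc(OCc2ccc(OCc3ccccc3)cc2)c2c(c1)O[C@H](c1ccc(OCc3ccccc3)cc1)[C@@H]2C(=O)OCC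
F6 | step 5 | (2R,3R)-6-bromo-4-{[4-(benzyloxy)benzyl]oxy}-2-[4-(benzyloxy)phenyl]-2,3-dihydro-1-benzofuran-3-carboxylic acid | Brc1cc(OCc2ccc(OCc3ccccc3)cc2)c2c(c1)O[C@@H](c1ccc(OCc3ccccc3)cc1)[C@@H]2C(O)=O
F7 | step 5 | (2S,3S)-6-bromo-4-{[4-(benzyloxy)benzyl]oxy}-2-[4-(benzyloxy)phenyl]-2,3-dihydro-1-benzofuran-3-carboxylic acid | Brc1cc(OCc2ccc(OCc3ccccc3)cc2)c2c(c1)O[C@H](c1ccc(OCc3ccccc3)cc1)[C@H]2C(O)=O
F8 | step 14 | (2S,3S)-6-[(2R,3R)-6-bromo-4-hydroxy-2-(4-hydroxyphenyl)-2,3-dihydro-1-benzofuran-3-yl]-2-(3,4-dihydroxyphenyl)-3-(3,5-dihydroxyphenyl)-2,3-dihydro-1-benzofuran-4-ol | Brc1cc(O)c2c(c1)O[C@@H](c1ccc(O)cc1)[C@@H]2c1cc(O)c3c(c1)O[C@H](c1ccc(O)c(O)c1)[C@H]3c1cc(O)cc(O)c1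
F9 | step 14 | heptaacetate of F8 | Brc1cc(OC(C)=O)c2c(c1)O[C@@H](c1ccc(OC(C)=O)cc1)[C@@H]2c1cc(OC(C)=O)c3c(c1)O[C@H](c1ccc(OC(C)=O)c(OC(C)=O)c1)[C@H]3c1cc(OC(C)=O)cc(OC(C)=O)c1
F10 | step 14 | octaacetate of 29 | CC(=O)Oc1ccc(/C=C/c2cc(OC(C)=O)c3c(c2)O[C@@H](c2ccc(OC(C)=O)cc2)[C@@H]3c2cc(OC(C)=O)c3c(c2)O[C@H](c2ccc(OC(C)=O)c(OC(C)=O)c2)[C@H]3c2cc(OC(C)=O)cc(OC(C)=O)c2)cc1
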